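## Retrosynthetic overview

1. Numbering is that of 2H-chromene (O1, C2, C3, C4, C4a, C5, C6, C7, C8, C8a); the carbocycle is C4a–C5–C6–C7–C8–C8a, and these numbers are used for the ring atoms of all six-membered intermediates, whatever the locants in their names.
2. Pyran last: O1–C8a by addition–elimination of a tertiary alkoxide onto the C8a ethoxy enol ether, C4–C4a by Sonogashira coupling and semihydrogenation; C2 (R) comes from (R)-dehydrolinalool (geraniol, Sharpless epoxidation, epoxy chloride fragmentation) and the acyl stereocenter from (R)-2-methylbutanoic acid.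
3. Carbocycle: two-carbon ring expansion of 3-ethoxy-4,4-dimethylcyclobutenone with the acyl ynol ether (4R)-1-methoxy-4-methylhex-1-yn-3-one (4π opening, [2+2], 4π opening, 6π closure), the alkyne ending up between C1 and C2 of the four-membered ring.
4. Enabling feature: C8 is a quaternary gem-dimethyl carbon bonded to the C7 carbonyl in a 2,4-dienone whose oxygens sit at C7, C5 and C8a. This blocked dienone is what a dienylketene 6π closure gives; the three oxygens come from ketene C=O (C7), ynol ether (C5) and cyclobutenone enol ether (C8a), so they arrive differentiated.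
5. Ring order: four-membered ring (step 1), carbocycle (step 4), pyran (step 11).

Key step: step 4

Assumption: (R)-2-methylbutanoic acid (5), the less common enantiomer, is taken as a purchasable starting material.

## Route

Step 1
Reactants: 1 isobutyryl chloride; 2 ethoxyacetylene
Product: 4 3-ethoxy-4,4-dimethylcyclobut-2-en-1-one, via dimethylketene 3 (not isolated)
Conditions: Et3N, Et2O, 0 °C → rt (2 in excess)
Reagents that add atoms: none
Why: In-situ dehydrochlorination gives the ketene, whose thermal ketene–ynol ether [2+2] cycloaddition is regioselective (ketene carbonyl carbon to the unsubstituted, nucleophilic alkyne carbon) and should give the 3-alkoxycyclobutenone; no stereocenter is formed.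

Step 2
Reactants: 5 (R)-2-methylbutanoic acid; 6 N,O-dimethylhydroxylamine hydrochloride
Product: 8 (2R)-N-methoxy-N,2-dimethylbutanamide, via acyl imidazolide 7 (not isolated)
Conditions: CDI, CH2Cl2, 0 °C → rt; then 6, rt
Reagents that add atoms: none
Why: Weinreb amide formation through the acyl imidazolide is a mild activation that does not pass through a ketene, so the R stereocenter of 5 should be kept.

Step 3
Reactants: 8 (2R)-N-methoxy-N,2-dimethylbutanamide; 9 chloroacetaldehyde dimethyl acetal
Product: 12 (4R)-1-methoxy-4-methylhex-1-yn-3-one, via lithium methoxyacetylide 10 (not isolated), via tetrahedral adduct 11 (not isolated)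
Conditions: 9, LiNEt2 (3 equiv, from Et2NH and n-BuLi), THF, 0 °C; then 8, −78 → −30 °C; inverse quench into cold 1 M HCl/Et2O
Reagents that add atoms: none
Why: Weinreb ketone synthesis, in which elimination of MeOH and HCl from the chloroacetal and deprotonation give the acetylide, which adds once to the amide and stays as the chelated adduct until the cold acidic quench, where the amines are protonated and cannot add to the ynone; the acetylide is too weak a base to enolize the amide at low temperature, so the R center should be kept.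

Step 4
Reactants: 4 3-ethoxy-4,4-dimethylcyclobut-2-en-1-one; 12 (4R)-1-methoxy-4-methylhex-1-yn-3-one
Product: 16 5-ethoxy-3-methoxy-6,6-dimethyl-2-[(2R)-2-methylbutanoyl]cyclohexa-2,4-dien-1-one, via vinylketene 13 (not isolated), via alkenylcyclobutenone 14 (not isolated), via dienylketene 15 (not isolated)
Conditions: PhMe (0.2 M in 12), 4 (1.5 equiv), sealed tube, 130 °C
Reagents that add atoms: none
Why: Proposed new method: thermal conrotatory 4π opening of 4 gives (2-ethoxyvinyl)ketene 13, which adds in a [2+2] sense to the push–pull ynol ether 12 (its acyl-bearing carbon, made nucleophilic by the methoxy donor, bonds to the ketene carbonyl carbon) to give 14, whose reversible 4π opening gives dienylketene 15 that closes by 6π electrocyclization, so that the alkyne is in effect inserted into the C1–C2 bond of the four-membered ring and the ring grows by two carbons; the closest known reaction type is the Danheiser benzannulation of cyclobutenones with alkoxy- or siloxyalkynes, which has not been shown with an acyl-substituted ynol ether or with a 3-alkoxy-4,4-dialkylcyclobutenone. The carbocycle closes in the disrotatory 6π mode between the ketene carbon (C7) and the dimethyl-substituted diene terminus (C8), and because C8 is quaternary the 2,4-dienone cannot tautomerize to a phenol and should be the end point. No new stereocenter remains (C4 of 14 is transient and becomes sp2), and the acyl α-stereocenter should not be touched under neutral, base-free thermal conditions. The step needs regioselectivity in the [2+2] event, which the polarization of both partners should secure, and the productive rotation sense in the opening of 14, which reversibility should secure since only the isomer with the alkenyl group cis to the ketene arm can cyclize; the methyl ynol ether is chosen because, unlike an ethyl one, it cannot fragment by a retro-ene path at this temperature. The three ring oxygens should come out differentiated: ketone at C7 from the ketene, methyl ether at C5 from 12, ethyl ether at C8a from 4.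

Step 5
Reactants: 16 5-ethoxy-3-methoxy-6,6-dimethyl-2-[(2R)-2-methylbutanoyl]cyclohexa-2,4-dien-1-one
Product: 17 5-ethoxy-4-iodo-3-methoxy-6,6-dimethyl-2-[(2R)-2-methylbutanoyl]cyclohexa-2,4-dien-1-one
Conditions: NIS, MeCN, 0 °C → rt, dark
Reagents that add atoms: N-iodosuccinimide, O=C1CCC(=O)N1I
Why: Electrophilic iodination at C4a, the only ring C–H and the nucleophilic β-carbon of the C8a ethoxy enol ether, should proceed through an oxocarbenium ion that loses the proton, while the acyl-blocked C6 cannot be substituted and no stereocenter is touched.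

Step 6
Reactants: 18 geraniol
Product: 19 [(2R,3R)-3-methyl-3-(4-methylpent-3-en-1-yl)oxiran-2-yl]methanol
Conditions: Ti(OiPr)4 (5 mol %), D-(−)-diethyl tartrate (7 mol %), t-BuOOH (isooctane), 4 Å MS, CH2Cl2, −20 °C
Reagents that add atoms: tert-butyl hydroperoxide, CC(C)(C)OO
Why: Sharpless asymmetric epoxidation, in which the Ti(OiPr)4/D-(−)-tartrate catalyst controls the face and should give the (2R,3R)-epoxide (mirror image of the (2S,3S)-epoxide formed with the L-(+)-tartrate), the isolated 6,7-alkene being left alone.

Step 7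
Reactants: 19 [(2R,3R)-3-methyl-3-(4-methylpent-3-en-1-yl)oxiran-2-yl]methanol
Product: 20 (2S,3R)-2-(chloromethyl)-3-methyl-3-(4-methylpent-3-en-1-yl)oxirane
Conditions: PPh3, CCl4, NaHCO3, reflux
Reagents that add atoms: carbon tetrachloride, ClC(Cl)(Cl)Cl
Why: Appel chlorination of the primary alcohol under neutral conditions should leave the epoxide and both stereocenters untouched (the C2 descriptor changes to S only through the priority of chlorine).

Step 8
Reactants: 20 (2S,3R)-2-(chloromethyl)-3-methyl-3-(4-methylpent-3-en-1-yl)oxirane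
Product: 22 (3R)-3,7-dimethyloct-6-en-1-yn-3-ol, via chlorovinyl carbinolate 21 (not isolated)
Conditions: n-BuLi (3.3 equiv), THF, −40 → −20 °C; then H2O
Reagents that add atoms: none
Why: Base-induced fragmentation of a 2,3-epoxy chloride to a propargylic alcohol (deprotonation at C1, β-elimination that opens the epoxide, then dehydrochlorination and acetylide formation) never breaks the C3–O bond, so the 3R configuration should be carried into the R carbinol.

Step 9
Reactants: 17 5-ethoxy-4-iodo-3-methoxy-6,6-dimethyl-2-[(2R)-2-methylbutanoyl]cyclohexa-2,4-dien-1-one; 22 (3R)-3,7-dimethyloct-6-en-1-yn-3-ol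
Product: 23 5-ethoxy-4-[(3R)-3-hydroxy-3,7-dimethyloct-6-en-1-yn-1-yl]-3-methoxy-6,6-dimethyl-2-[(2R)-2-methylbutanoyl]cyclohexa-2,4-dien-1-one
Conditions: PdCl2(PPh3)2 (5 mol %), CuI (10 mol %), i-Pr2NEt, THF, rt, degassed
Reagents that add atoms: none
Why: Sonogashira coupling of the α-iodo-enone-type vinyl iodide with the terminal alkyne, run with a tertiary amine because a primary or secondary amine would displace the activated C5 methoxy group; the tertiary hydroxyl cannot reach the ring across the linear alkyne and no stereocenter is touched.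

Step 10
Reactants: 23 5-ethoxy-4-[(3R)-3-hydroxy-3,7-dimethyloct-6-en-1-yn-1-yl]-3-methoxy-6,6-dimethyl-2-[(2R)-2-methylbutanoyl]cyclohexa-2,4-dien-1-one
Product: 24 5-ethoxy-3-hydroxy-4-[(3R)-3-hydroxy-3,7-dimethyloct-6-en-1-yn-1-yl]-6,6-dimethyl-2-[(2R)-2-methylbutanoyl]cyclohexa-2,4-dien-1-one
Conditions: LiOH·H2O, THF/H2O, 0 °C; then cold dilute HCl to pH 4
Reagents that add atoms: lithium hydroxide, [Li+].[OH-]
Why: Addition–elimination of hydroxide (vinylogous ester saponification) should occur at C5, the β-carbon shared by the ring ketone and the acyl ketone, far faster than at the singly activated C8a ethoxy carbon, and the triketonate then formed protects the ring against further attack; the stereocenters are not involved.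

Step 11
Reactants: 24 5-ethoxy-3-hydroxy-4-[(3R)-3-hydroxy-3,7-dimethyloct-6-en-1-yn-1-yl]-6,6-dimethyl-2-[(2R)-2-methylbutanoyl]cyclohexa-2,4-dien-1-one
Product: 26 (2R)-5-hydroxy-2,8,8-trimethyl-6-[(2R)-2-methylbutanoyl]-2-(4-methylpent-3-en-1-yl)-2H-chromen-7(8H)-one, via (Z)-alkene 25 (not isolated)
Conditions: H2 (1 atm), Pd/CaCO3 poisoned with Pb(OAc)2, quinoline, Et3N, EtOAc, rt; filter; then KOt-Bu (2.5 equiv), THF, 0 °C → rt; cold dilute HCl to pH 4
Reagents that add atoms: none
Why: Lindlar syn-semihydrogenation should give the (Z)-alkene and so bring the tertiary hydroxyl within reach of C8a, where, with the C5 oxygen held as the non-electrophilic triketonate, the alkoxide can only add to the ethoxy-bearing carbon and expel ethoxide (6-endo addition–elimination, a vinylogous transesterification); C2 is the untouched carbinol carbon of 22 (C–O bond never broken, hence R), base avoids ionization of the tertiary allylic alcohol and the low temperature avoids epimerization by reversible oxa-6π opening.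

## Compound list

1 | isobutyryl chloride | CC(C)C(=O)Cl | starting material
2 | ethoxyacetylene | CCOC#C | starting material
3 | dimethylketene | CC(C)=C=O | intermediate
4 | 3-ethoxy-4,4-dimethylcyclobut-2-en-1-one | CCOC1=CC(=O)C1(C)C | intermediate
5 | (R)-2-methylbutanoic acid | CC[C@@H](C)C(=O)O | starting material
6 | N,O-dimethylhydroxylamine hydrochloride | CNOC.Cl | starting material
7 | (2R)-1-(imidazol-1-yl)-2-methylbutan-1-one | CC[C@@H](C)C(=O)n1ccnc1 | intermediate
8 | (2R)-N-methoxy-N,2-dimethylbutanamide | CC[C@@H](C)C(=O)N(C)OC | intermediate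
9 | chloroacetaldehyde dimethyl acetal | COC(CCl)OC | starting material
10 | lithium methoxyacetylide | [Li+].[C-]#COC | intermediate
11 | lithium (4R)-1-methoxy-3-[methoxy(methyl)amino]-4-methylhex-1-yn-3-olate (C3 unassigned) | CC[C@@H](C)C([O-])(C#COC)N(C)OC.[Li+] | intermediate
12 | (4R)-1-methoxy-4-methylhex-1-yn-3-one | CC[C@@H](C)C(=O)C#COC | intermediate
13 | 3-ethoxy-4-methylpenta-1,3-dien-1-one | CCOC(C=C=O)=C(C)C | intermediate
14 | 4-(1-ethoxy-2-methylprop-1-en-1-yl)-3-methoxy-2-[(2R)-2-methylbutanoyl]cyclobut-2-en-1-one (C4 epimers) | CC[C@@H](C)C(=O)C1=C(OC)C(C(OCC)=C(C)C)C1=O | intermediate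
15 | (3E)-5-ethoxy-3-methoxy-6-methyl-2-[(2R)-2-methylbutanoyl]hepta-1,3,5-trien-1-one | CC[C@@H](C)C(=O)C(=C=O)/C(OC)=C\C(OCC)=C(C)C | intermediate
16 | 5-ethoxy-3-methoxy-6,6-dimethyl-2-[(2R)-2-methylbutanoyl]cyclohexa-2,4-dien-1-one | CC[C@@H](C)C(=O)C1=C(OC)C=C(OCC)C(C)(C)C1=O | intermediate
17 | 5-ethoxy-4-iodo-3-methoxy-6,6-dimethyl-2-[(2R)-2-methylbutanoyl]cyclohexa-2,4-dien-1-one | CC[C@@H](C)C(=O)C1=C(OC)C(I)=C(OCC)C(C)(C)C1=O | intermediate
18 | geraniol | CC(C)=CCC/C(C)=C/CO | starting material
19 | [(2R,3R)-3-methyl-3-(4-methylpent-3-en-1-yl)oxiran-2-yl]methanol | OC[C@H]1O[C@]1(C)CCC=C(C)C | intermediate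
20 | (2S,3R)-2-(chloromethyl)-3-methyl-3-(4-methylpent-3-en-1-yl)oxirane | ClC[C@H]1O[C@]1(C)CCC=C(C)C | intermediate
21 | lithium (3R)-1-chloro-3,7-dimethylocta-1,6-dien-3-olate | [Li+].[O-][C@](C)(CCC=C(C)C)C=CCl | intermediate
22 | (3R)-3,7-dimethyloct-6-en-1-yn-3-ol | O[C@](C)(CCC=C(C)C)C#C | intermediate
23 | 5-ethoxy-4-[(3R)-3-hydroxy-3,7-dimethyloct-6-en-1-yn-1-yl]-3-methoxy-6,6-dimethyl-2-[(2R)-2-methylbutanoyl]cyclohexa-2,4-dien-1-one | CC[C@@H](C)C(=O)C1=C(OC)C(C#C[C@](C)(O)CCC=C(C)C)=C(OCC)C(C)(C)C1=O | intermediate
24 | 5-ethoxy-3-hydroxy-4-[(3R)-3-hydroxy-3,7-dimethyloct-6-en-1-yn-1-yl]-6,6-dimethyl-2-[(2R)-2-methylbutanoyl]cyclohexa-2,4-dien-1-one | CC[C@@H](C)C(=O)C1=C(O)C(C#C[C@](C)(O)CCC=C(C)C)=C(OCC)C(C)(C)C1=O | intermediate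
25 | 5-ethoxy-3-hydroxy-4-[(1Z,3R)-3-hydroxy-3,7-dimethylocta-1,6-dien-1-yl]-6,6-dimethyl-2-[(2R)-2-methylbutanoyl]cyclohexa-2,4-dien-1-one | CC[C@@H](C)C(=O)C1=C(O)C(/C=C\[C@](C)(O)CCC=C(C)C)=C(OCC)C(C)(C)C1=O | intermediate
26 | (2R)-5-hydroxy-2,8,8-trimethyl-6-[(2R)-2-methylbutanoyl]-2-(4-methylpent-3-en-1-yl)-2H-chromen-7(8H)-one | CC[C@@H](C)C(=O)C1=C(O)C2=C(O[C@](C)(CCC=C(C)C)C=C2)C(C)(C)C1=O | target

## Step count and risks

Total step count: 11. Longest linear sequence: 7 steps (steps 2, 3, 4, 5, 9, 10, 11, from 5).

Steps most likely to fail: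

**Step 4 (proposed new method).** Capture of the vinylketene by the electron-poor ynol ether may be too slow, so that the ketene only recloses, oligomerizes or escapes by a [1,5]-hydrogen shift from its cis-methyl group while 12 decomposes on heating. The fallback uses known chemistry, sets out from 4 and comes back at 16. The same thermal annulation with the electron-rich (triisopropylsiloxy)ethyne, an established siloxyalkyne partner for this benzannulation, should give 5-ethoxy-6,6-dimethyl-3-(triisopropylsiloxy)cyclohexa-2,4-dien-1-one F1. Desilylation (Bu4NF, AcOH, THF, 0 °C) should give 5-ethoxy-4,4-dimethylcyclohex-5-ene-1,3-dione F2. O-acylation with 5 (DCC, DMAP, CH2Cl2) and in-situ 1,3-acyl shift to carbon should give 5-ethoxy-3-hydroxy-6,6-dimethyl-2-[(2R)-2-methylbutanoyl]cyclohexa-2,4-dien-1-one F3, to be checked for epimerization of the acyl center. O-methylation with TMSCHN2 (PhMe/MeOH, 0 °C) at the unhindered C5 enol oxygen (the C7 oxygen is screened by quaternary C8) should then give 16.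

**Step 11.** The addition–elimination at C8a may be sluggish because the ring is deactivated as the triketonate. The enyne may be over-reduced or the alkynyl triketone cycloisomerized on the palladium surface. If closure is forced by heating, the C2 configuration may erode by reversible oxa-6π ring opening. The fallback moves the pyran closure ahead of the ring expansion, onto a neutral and strained vinylogous ester; it sets out from 4 and 22 and comes back at 26. Iodination of 4 (NIS, MeCN) should give 3-ethoxy-2-iodo-4,4-dimethylcyclobut-2-en-1-one F4. Sonogashira coupling with 22 (PdCl2(PPh3)2, CuI, i-Pr2NEt) should give 3-ethoxy-2-[(3R)-3-hydroxy-3,7-dimethyloct-6-en-1-yn-1-yl]-4,4-dimethylcyclobut-2-en-1-one F5. Semihydrogenation (H2, Pd/CaCO3 poisoned with Pb(OAc)2) should give 3-ethoxy-2-[(1Z,3R)-3-hydroxy-3,7-dimethylocta-1,6-dien-1-yl]-4,4-dimethylcyclobut-2-en-1-one F6. Catalytic KOt-Bu should close F6 at the cyclobutenone C3 to (3R)-3,8,8-trimethyl-3-(4-methylpent-3-en-1-yl)-2-oxabicyclo[4.2.0]octa-1(6),4-dien-7-one F7. Annulation of F7 with 12 as in step 4, at the lowest temperature that turns over, should give (2R)-5-methoxy-2,8,8-trimethyl-6-[(2R)-2-methylbutanoyl]-2-(4-methylpent-3-en-1-yl)-2H-chromen-7(8H)-one F8, and LiOH as in step 10 should give 26. This order exposes the 2H-pyran to heat, so the configurational purity at C2 would have to be checked.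

**Step 3.** The liberated amines may add to the ynone, or the ynol ether may be hydrated by acid, while the ketone is released from the tetrahedral adduct. The fallback replaces the amide addition by an acylative Stille coupling under neutral, amine-free conditions; it sets out from 9 and 5 and comes back at 12. Lithium methoxyacetylide 10, generated as before, is quenched with Bu3SnCl to give tributyl(methoxyethynyl)stannane F9, which is freed from amines by distillation. Acid 5 is converted with oxalyl chloride and catalytic DMF into (2R)-2-methylbutanoyl chloride F10. Coupling of F9 and F10 (PdCl2(PPh3)2, PhMe, 60 °C) should give 12.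

Further compounds
F1 | step 4 | 5-ethoxy-6,6-dimethyl-3-(triisopropylsiloxy)cyclohexa-2,4-dien-1-one | CCOC1=CC(O[Si](C(C)C)(C(C)C)C(C)C)=CC(=O)C1(C)C
F2 | step 4 | 5-ethoxy-4,4-dimethylcyclohex-5-ene-1,3-dione | CCOC1=CC(=O)CC(=O)C1(C)C
F3 | step 4 | 5-ethoxy-3-hydroxy-6,6-dimethyl-2-[(2R)-2-methylbutanoyl]cyclohexa-2,4-dien-1-one | CC[C@@H](C)C(=O)C1=C(O)C=C(OCC)C(C)(C)C1=O
F4 | step 11 | 3-ethoxy-2-iodo-4,4-dimethylcyclobut-2-en-1-one | CCOC1=C(I)C(=O)C1(C)C
F5 | step 11 | 3-ethoxy-2-[(3R)-3-hydroxy-3,7-dimethyloct-6-en-1-yn-1-yl]-4,4-dimethylcyclobut-2-en-1-one | CCOC1=C(C#C[C@](C)(O)CCC=C(C)C)C(=O)C1(C)C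
F6 | step 11 | 3-ethoxy-2-[(1Z,3R)-3-hydroxy-3,7-dimethylocta-1,6-dien-1-yl]-4,4-dimethylcyclobut-2-en-1-one | CCOC1=C(/C=C\[C@](C)(O)CCC=C(C)C)C(=O)C1(C)C
F7 | step 11 | (3R)-3,8,8-trimethyl-3-(4-methylpent-3-en-1-yl)-2-oxabicyclo[4.2.0]octa-1(6),4-dien-7-one | O=C1C2=C(O[C@](C)(CCC=C(C)C)C=C2)C1(C)C
F8 | step 11 | (2R)-5-methoxy-2,8,8-trimethyl-6-[(2R)-2-methylbutanoyl]-2-(4-methylpent-3-en-1-yl)-2H-chromen-7(8H)-one | CC[C@@H](C)C(=O)C1=C(OC)C2=C(O[C@](C)(CCC=C(C)C)C=C2)C(C)(C)C1=O
F9 | step 3 | tributyl(methoxyethynyl)stannane | CCCC[Sn](CCCC)(CCCC)C#COC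
F10 | step 3 | (2R)-2-methylbutanoyl chloride | CC[C@@H](C)C(=O)Cl
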